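**Retrosynthetic overview**

1. The strategy rests on the E-disubstituted C15=C15′ alkene at the centre of the chain of ten conjugated C=C bonds. It divides the C40 skeleton into two C20 halves that differ only at their ends (cyclohexene ring C1–C6 with the C6 stereocentre; open C1′–C6′ ψ end). C15 and C15′ are both primary allylic carbons, so one sulfur atom can bridge them.
2. C15=C15′ is disconnected to the bis-allylic sulfone C15–SO2–C15′ (Ramberg–Bäcklund contraction, SO2 extrusion).
3. The sulfone comes from the sulfide, and the sulfide from an ε-C20 thioacetate and a ψ-C20 allylic bromide.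
4. Each C20 allylic alcohol comes from a C13 methyl ketone by a C2 and then a C5 Horner–Wadsworth–Emmons homologation: (R)-α-ionone (resolved) and (3E,5E)-pseudoionone.
5. No ring of the target is formed. The only ring (C1–C6) and the C6 centre come intact from α-ionone; the key step closes and destroys only a transient thiirane 1,1-dioxide.

Key step: step 16

**Remarks on the chemistry (assumptions)**

- Pseudoionone is taken as the (3E,5E) isomer. Commercial material that also holds the (5Z) isomer would be fractionated first, because a 5′Z bond would be carried through to the end.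
- Carotenoid numbering is used (C1–C15 for the ε half, primed numbers for the ψ half). All polyenes are handled under argon, in dim light and free of acid.
- The target has twelve C=C bonds, ten of them conjugated.

**Route**

Step 1
Reactants: 1 (±)-α-ionone
Product: 2 (R)-α-ionone
Conditions: preparative SFC, cellulose tris(3,5-dimethylphenylcarbamate) on silica, CO2/i-PrOH, 35 °C; the dextrorotatory enantiomer is collected
Reagents that add atoms: none
Why: Direct enantiomer separation on a polysaccharide chiral stationary phase (physical resolution) should supply the (R) ketone, identified by the known dextrorotatory sense of that enantiomer, and so sets the C6 centre of the target, which no later step forms or touches.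

Step 2
Reactants: 2 (R)-α-ionone; 3 triethyl phosphonoacetate
Product: 4 ε-C15 ester, ethyl (2E,4E)-3-methyl-5-[(1R)-2,6,6-trimethylcyclohex-2-en-1-yl]penta-2,4-dienoate
Conditions: 3, NaH, THF, 0 °C; then 2, 0 °C to rt; chromatography removes the (2Z) isomer
Reagents that add atoms: triethyl phosphonoacetate (3), CCOC(=O)CP(=O)(OCC)OCC
Why: Horner–Wadsworth–Emmons olefination of the methyl ketone should give mainly the (9E) enoate with the ester trans to the dienyl chain, and the preformed, weakly basic phosphonate anion should leave the doubly allylic C6–H and hence the (6R) centre untouched.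

Step 3
Reactants: 4 ε-C15 ester
Product: 5 ε-C15 alcohol, (2E,4E)-3-methyl-5-[(1R)-2,6,6-trimethylcyclohex-2-en-1-yl]penta-2,4-dien-1-ol
Conditions: DIBAL-H, CH2Cl2, −78 °C; aq. Rochelle salt
Reagents that add atoms: none
Why: DIBAL-H reduction of the conjugated ester by 1,2-hydride delivery at low temperature should give the primary allylic alcohol without touching the diene or the ring alkene.

Step 4
Reactants: 5 ε-C15 alcohol
Product: 6 ε-C15 aldehyde, (2E,4E)-3-methyl-5-[(1R)-2,6,6-trimethylcyclohex-2-en-1-yl]penta-2,4-dienal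
Conditions: MnO2, CH2Cl2, rt, dark
Reagents that add atoms: none
Why: Allylic oxidation on activated MnO2 is selective for allylic alcohols and neutral, so alkene geometry and C6 should be preserved.

Step 5
Reactants: 6 ε-C15 aldehyde; 7 triethyl 3-methyl-4-phosphonocrotonate
Product: 8 ε-C20 ester, ethyl (2E,4E,6E,8E)-3,7-dimethyl-9-[(1R)-2,6,6-trimethylcyclohex-2-en-1-yl]nona-2,4,6,8-tetraenoate
Conditions: 7, n-BuLi, THF/DMPU, −78 °C; then 6, −78 to 0 °C
Reagents that add atoms: triethyl 3-methyl-4-phosphonocrotonate (7), CCOC(=O)/C=C(C)/CP(=O)(OCC)OCC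
Why: Horner–Wadsworth–Emmons reaction of the enal with the lithiated vinylogous phosphonoacetate, which reacts at the carbon next to phosphorus, should form C11=C12 as the E alkene and bring in C13=C14 as its more stable E isomer.

Step 6
Reactants: 8 ε-C20 ester
Product: 9 ε-C20 alcohol, (2E,4E,6E,8E)-3,7-dimethyl-9-[(1R)-2,6,6-trimethylcyclohex-2-en-1-yl]nona-2,4,6,8-tetraen-1-ol
Conditions: DIBAL-H, CH2Cl2, −78 °C; aq. Rochelle salt
Reagents that add atoms: none
Why: DIBAL-H ester reduction as in step 3 should give the C15 primary allylic alcohol with the tetraene intact.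

Step 7
Reactants: 9 ε-C20 alcohol
Product: 10 ε-C20 thioacetate, S-[(2E,4E,6E,8E)-3,7-dimethyl-9-[(1R)-2,6,6-trimethylcyclohex-2-en-1-yl]nona-2,4,6,8-tetraen-1-yl] ethanethioate
Conditions: PPh3, DIAD, THF, 0 °C; then 9, AcSH, 0 °C to rt, dark
Reagents that add atoms: thioacetic acid, CC(=O)S
Why: In this Mitsunobu reaction the alkoxyphosphonium ion should be displaced at the primary C15 by thioacetate under neutral conditions, with no free allylic cation that could expose C6–H to elimination.

Step 8
Reactants: 11 (3E,5E)-pseudoionone; 3 triethyl phosphonoacetate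
Product: 12 ψ-C15 ester, ethyl (2E,4E,6E)-3,7,11-trimethyldodeca-2,4,6,10-tetraenoate
Conditions: 3, NaH, THF, 0 °C; then 11, 0 °C to rt; chromatography removes the (2Z) isomer
Reagents that add atoms: triethyl phosphonoacetate (3), CCOC(=O)CP(=O)(OCC)OCC
Why: Horner–Wadsworth–Emmons olefination of the dienyl methyl ketone, as in step 2, should give mainly the (9′E) trienoate.

Step 9
Reactants: 12 ψ-C15 ester
Product: 13 ψ-C15 alcohol, (2E,4E,6E)-3,7,11-trimethyldodeca-2,4,6,10-tetraen-1-ol
Conditions: DIBAL-H, CH2Cl2, −78 °C; aq. Rochelle salt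
Reagents that add atoms: none
Why: DIBAL-H 1,2-reduction of the conjugated ester should give the primary allylic alcohol and leave the triene and the isolated alkene untouched.

Step 10
Reactants: 13 ψ-C15 alcohol
Product: 14 ψ-C15 aldehyde, (2E,4E,6E)-3,7,11-trimethyldodeca-2,4,6,10-tetraenal
Conditions: MnO2, CH2Cl2, rt, dark
Reagents that add atoms: none
Why: Allylic oxidation with MnO2 should stop at the trienal under neutral conditions.

Step 11
Reactants: 14 ψ-C15 aldehyde; 7 triethyl 3-methyl-4-phosphonocrotonate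
Product: 15 ψ-C20 ester, ethyl (2E,4E,6E,8E,10E)-3,7,11,15-tetramethylhexadeca-2,4,6,8,10,14-hexaenoate
Conditions: 7, n-BuLi, THF/DMPU, −78 °C; then 14, −78 to 0 °C
Reagents that add atoms: triethyl 3-methyl-4-phosphonocrotonate (7), CCOC(=O)/C=C(C)/CP(=O)(OCC)OCC
Why: Horner–Wadsworth–Emmons reaction as in step 5 should form C11′=C12′ as the E alkene and deliver the (13′E) pentaenoate.

Step 12
Reactants: 15 ψ-C20 ester
Product: 16 ψ-C20 alcohol, (2E,4E,6E,8E,10E)-3,7,11,15-tetramethylhexadeca-2,4,6,8,10,14-hexaen-1-ol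
Conditions: DIBAL-H, CH2Cl2, −78 °C; aq. Rochelle salt
Reagents that add atoms: none
Why: DIBAL-H ester reduction should give the C15′ primary allylic alcohol with the pentaene intact.

Step 13
Reactants: 16 ψ-C20 alcohol
Product: 17 ψ-C20 bromide, (2E,4E,6E,8E,10E)-1-bromo-3,7,11,15-tetramethylhexadeca-2,4,6,8,10,14-hexaene
Conditions: PBr3, pyridine (cat.), Et2O, −30 °C, dark; cold aq. NaHCO3; the dried solution is used at once
Reagents that add atoms: phosphorus tribromide, BrP(Br)Br
Why: Bromination of the primary allylic alcohol with PBr3 proceeds through the phosphite ester and bromide attack at C15′, and low temperature, a trace of pyridine and immediate use should keep the pentaenylic bromide from ionising.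

Step 14
Reactants: 10 ε-C20 thioacetate; 17 ψ-C20 bromide
Product: 19 C20 ε-polyenyl C20 ψ-polyenyl sulfide (C15–S–C15′), via sodium thiolate 18 (not isolated)
Conditions: 10, NaOMe, THF/MeOH, 0 °C, Ar; then 17 in THF, −30 to 0 °C
Reagents that add atoms: none
Why: Methoxide cleaves the thioester to thiolate 18, a soft and strong nucleophile that should displace the primary allylic bromide at C15′ directly (thioether synthesis by S-alkylation) faster than SN2′ attack, solvolysis or elimination.

Step 15
Reactants: 19 C15–S–C15′ sulfide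
Product: 21 C20 ε-polyenyl C20 ψ-polyenyl sulfone (C15–SO2–C15′), via sulfoxide 20 (not isolated)
Conditions: 30% H2O2, (NH4)6Mo7O24·4H2O (cat.), EtOH/THF, 0 °C to rt, dark
Reagents that add atoms: hydrogen peroxide, OO
Why: In this molybdate-catalysed sulfide oxidation the peroxomolybdate should transfer oxygen to sulfur, first to sulfoxide 20 and then to the sulfone, much faster than to any of the eleven C=C bonds, so a controlled amount of H2O2 should leave the polyene intact.

Step 16
Reactants: 21 C15–SO2–C15′ sulfone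
Product: 24 (6R)-ε,ψ-carotene (all-E), via α-bromo sulfone 22 (not isolated), via trans-episulfone 23 (not isolated)
Conditions: CBr2F2, KOH/Al2O3, t-BuOH/CH2Cl2, 0 °C to rt, Ar, dark; then heptane, reflux, Ar, dark; crystallisation
Reagents that add atoms: none
Why: Hydroxide on alumina removes a proton next to sulfur at C15 or C15′, the allylic carbanion takes bromine from CBr2F2 to give α-bromo sulfone 22, and a second deprotonation on the other side displaces bromide intramolecularly to form the C15–C15′ σ bond in episulfone 23, which loses SO2 to leave the C15=C15′ double bond. The closest known reaction type is the one-flask Ramberg–Bäcklund olefination of diallylic sulfones to conjugated trienes and higher polyenes with in situ α-halogenation. The only ring closed is the three-membered thiirane 1,1-dioxide (3-exo-tet, carbanion onto the carbon bearing bromine); it is not retained, and the six-membered ring of the target is present from the start. No stereocentre is formed, and C6 should survive because its doubly allylic C–H is far less acidic than the four α-sulfonyl protons under this mild heterogeneous base at or below room temperature. The step needs halogenation and closure at the α-carbons, not at vinylogous positions, which the sulfonyl group secures by localising carbanion reactivity on the carbons it bears, and it does not need the two halves to be told apart, since bromination at either α-carbon converges on the same episulfone. The E geometry at C15=C15′ should come from base-mediated epimerisation of the episulfone to its trans isomer before SO2 loss, and any (15Z) isomer is converted thermally in hot heptane, from which the all-E compound crystallises.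

**Compound list**

1 | (±)-α-ionone, racemic (3E)-4-(2,6,6-trimethylcyclohex-2-en-1-yl)but-3-en-2-one | CC(=O)/C=C/C1C(C)=CCCC1(C)C | starting material
2 | (R)-α-ionone, (3E)-4-[(1R)-2,6,6-trimethylcyclohex-2-en-1-yl]but-3-en-2-one | CC(=O)/C=C/[C@H]1C(C)=CCCC1(C)C | intermediate
3 | triethyl phosphonoacetate | CCOC(=O)CP(=O)(OCC)OCC | starting material
4 | ε-C15 ester, ethyl (2E,4E)-3-methyl-5-[(1R)-2,6,6-trimethylcyclohex-2-en-1-yl]penta-2,4-dienoate | CCOC(=O)/C=C(C)/C=C/[C@H]1C(C)=CCCC1(C)C | intermediate
5 | ε-C15 alcohol, (2E,4E)-3-methyl-5-[(1R)-2,6,6-trimethylcyclohex-2-en-1-yl]penta-2,4-dien-1-ol | OC/C=C(C)/C=C/[C@H]1C(C)=CCCC1(C)C | intermediate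
6 | ε-C15 aldehyde, (2E,4E)-3-methyl-5-[(1R)-2,6,6-trimethylcyclohex-2-en-1-yl]penta-2,4-dienal | O=C/C=C(C)/C=C/[C@H]1C(C)=CCCC1(C)C | intermediate
7 | triethyl 3-methyl-4-phosphonocrotonate, ethyl (2E)-4-(diethoxyphosphoryl)-3-methylbut-2-enoate | CCOC(=O)/C=C(C)/CP(=O)(OCC)OCC | starting material
8 | ε-C20 ester, ethyl (2E,4E,6E,8E)-3,7-dimethyl-9-[(1R)-2,6,6-trimethylcyclohex-2-en-1-yl]nona-2,4,6,8-tetraenoate | CCOC(=O)/C=C(C)/C=C/C=C(C)/C=C/[C@H]1C(C)=CCCC1(C)C | intermediate
9 | ε-C20 alcohol ((6R)-α-retinol), (2E,4E,6E,8E)-3,7-dimethyl-9-[(1R)-2,6,6-trimethylcyclohex-2-en-1-yl]nona-2,4,6,8-tetraen-1-ol | OC/C=C(C)/C=C/C=C(C)/C=C/[C@H]1C(C)=CCCC1(C)C | intermediate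
10 | ε-C20 thioacetate, S-[(2E,4E,6E,8E)-3,7-dimethyl-9-[(1R)-2,6,6-trimethylcyclohex-2-en-1-yl]nona-2,4,6,8-tetraen-1-yl] ethanethioate | CC(=O)SC/C=C(C)/C=C/C=C(C)/C=C/[C@H]1C(C)=CCCC1(C)C | intermediate
11 | pseudoionone, (3E,5E)-6,10-dimethylundeca-3,5,9-trien-2-one | CC(C)=CCC/C(C)=C/C=C/C(C)=O | starting material
12 | ψ-C15 ester, ethyl (2E,4E,6E)-3,7,11-trimethyldodeca-2,4,6,10-tetraenoate | CCOC(=O)/C=C(C)/C=C/C=C(C)/CCC=C(C)C | intermediate
13 | ψ-C15 alcohol, (2E,4E,6E)-3,7,11-trimethyldodeca-2,4,6,10-tetraen-1-ol | OC/C=C(C)/C=C/C=C(C)/CCC=C(C)C | intermediate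
14 | ψ-C15 aldehyde, (2E,4E,6E)-3,7,11-trimethyldodeca-2,4,6,10-tetraenal | O=C/C=C(C)/C=C/C=C(C)/CCC=C(C)C | intermediate
15 | ψ-C20 ester, ethyl (2E,4E,6E,8E,10E)-3,7,11,15-tetramethylhexadeca-2,4,6,8,10,14-hexaenoate | CCOC(=O)/C=C(C)/C=C/C=C(C)/C=C/C=C(C)/CCC=C(C)C | intermediate
16 | ψ-C20 alcohol, (2E,4E,6E,8E,10E)-3,7,11,15-tetramethylhexadeca-2,4,6,8,10,14-hexaen-1-ol | OC/C=C(C)/C=C/C=C(C)/C=C/C=C(C)/CCC=C(C)C | intermediate
17 | ψ-C20 bromide, (2E,4E,6E,8E,10E)-1-bromo-3,7,11,15-tetramethylhexadeca-2,4,6,8,10,14-hexaene | BrC/C=C(C)/C=C/C=C(C)/C=C/C=C(C)/CCC=C(C)C | intermediate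
18 | sodium ε-C20 thiolate, sodium salt of the thiol corresponding to alcohol 9 | [Na+].[S-]C/C=C(C)/C=C/C=C(C)/C=C/[C@H]1C(C)=CCCC1(C)C | intermediate
19 | C15–S–C15′ sulfide: the (2E,4E,6E,8E)-3,7-dimethyl-9-[(1R)-2,6,6-trimethylcyclohex-2-en-1-yl]nona-2,4,6,8-tetraenyl and (2E,4E,6E,8E,10E)-3,7,11,15-tetramethylhexadeca-2,4,6,8,10,14-hexaenyl groups on one sulfur | CC(C)=CCC/C(C)=C/C=C/C(C)=C/C=C/C(C)=C/CSC/C=C(C)/C=C/C=C(C)/C=C/[C@H]1C(C)=CCCC1(C)C | intermediate
20 | C15–S(O)–C15′ sulfoxide of 19 (both configurations at sulfur) | CC(C)=CCC/C(C)=C/C=C/C(C)=C/C=C/C(C)=C/CS(=O)C/C=C(C)/C=C/C=C(C)/C=C/[C@H]1C(C)=CCCC1(C)C | intermediate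
21 | C20 ε-polyenyl C20 ψ-polyenyl sulfone (C15–SO2–C15′, 6R) | CC(C)=CCC/C(C)=C/C=C/C(C)=C/C=C/C(C)=C/CS(=O)(=O)C/C=C(C)/C=C/C=C(C)/C=C/[C@H]1C(C)=CCCC1(C)C | intermediate
22 | α-bromo sulfone: 21 with bromine on C15 (shown; the C15′ regioisomer reacts alike), both epimers at the CHBr carbon | CC(C)=CCC/C(C)=C/C=C/C(C)=C/C=C/C(C)=C/CS(=O)(=O)C(Br)/C=C(C)/C=C/C=C(C)/C=C/[C@H]1C(C)=CCCC1(C)C | intermediate
23 | trans-episulfone: trans-2,3-disubstituted thiirane 1,1-dioxide built from C15 and C15′ (one of the two trans diastereomers shown) | CC(C)=CCC/C(C)=C/C=C/C(C)=C/C=C/C(C)=C/[C@@H]1[C@@H](/C=C(C)/C=C/C=C(C)/C=C/[C@H]2C(C)=CCCC2(C)C)S1(=O)=O | intermediate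
24 | (6R)-ε,ψ-carotene, all-E | CC(C)=CCC/C(C)=C/C=C/C(C)=C/C=C/C(C)=C/C=C/C=C(C)/C=C/C=C(C)/C=C/[C@H]1C(C)=CCCC1(C)C | target

**Step count**

- Total: 16 steps.
- Longest linear sequence: 10 steps (steps 1–7, 14, 15, 16).

**Steps most likely to fail**

1. Step 16 (key step). Three processes may intervene:
   - base-mediated prototropic shift of the allylic sulfone into conjugation before bromine transfer, or bromination and closure at a vinylogous position;
   - addition of the difluorocarbene released from CBr2F2 to the two isolated trisubstituted alkenes;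
   - incomplete conversion of the (15Z) isomer.

   Fallback: it sets out from bromide 17 and alcohol 9 and forms C15=C15′ by Wittig olefination. Bromide 17 with PPh3 in toluene at rt should give the ψ-C20 triphenylphosphonium bromide F1. Alcohol 9 is oxidised with MnO2 in CH2Cl2 to the ε-C20 aldehyde F2. The ylide from F1 (NaOMe, MeOH/CH2Cl2, 0 °C) is condensed with F2, and the heptane isomerisation and crystallisation of step 16 bring the route back at 24.

2. Step 15. Oxygen transfer may not stop at sulfur (epoxidation of the C1′=C2′ and C4=C5 alkenes or degradation of the conjugated chains), and the allylic sulfoxide may undergo a [2,3]-sigmatropic shift to a sulfenate before the second oxidation.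

   Fallback: it sets out from bromide 17 and alcohol 9 and builds the sulfone without any oxidation at sulfur.
   - Bromide 17 is S-alkylated with sodium 3-methoxy-3-oxopropane-1-sulfinate (COC(=O)CCS(=O)[O-].[Na+]) in DMSO at rt to give the ψ-C20 sulfonylpropanoate F3.
   - NaOMe in THF/MeOH at 0 °C removes methyl acrylate by retro-Michael cleavage and leaves the sodium ψ-C20 sulfinate F4.
   - Alcohol 9 is converted with PBr3 in Et2O at −30 °C into the ε-C20 bromide F5.
   - S-alkylation of F4 with F5 in DMF at 0 °C returns to the route at sulfone 21.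

3. Step 13. The pentaenylic bromide may ionise during its formation or handling, with allylic transposition, loss of the 13′E geometry or loss of HBr to a retro-type hexaene before sulfur attacks.

   Fallback: it sets out from alcohol 16 and thioacetate 10 and uses no C20 halide. Alcohol 16 with methyl chloroformate and pyridine in CH2Cl2 at 0 °C gives the ψ-C20 methyl carbonate F6. Thioacetate 10 is cleaved with NaOMe in THF/MeOH and neutralised with aq. NH4Cl to the ε-C20 thiol F7. Allylic substitution of F6 by F7 with Pd2(dba)3 (zerovalent palladium) and dppb in THF at rt proceeds through the π-allyl complex with loss of CO2 and methanol and sulfur attack at the unhindered C15′ terminus, and comes back at sulfide 19.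

**Further compounds**

F1 | step 16 | [(2E,4E,6E,8E,10E)-3,7,11,15-tetramethylhexadeca-2,4,6,8,10,14-hexaen-1-yl]triphenylphosphonium bromide | CC(C)=CCC/C(C)=C/C=C/C(C)=C/C=C/C(C)=C/C[P+](c1ccccc1)(c1ccccc1)c1ccccc1.[Br-]
F2 | step 16 | ε-C20 aldehyde ((6R)-α-retinal), (2E,4E,6E,8E)-3,7-dimethyl-9-[(1R)-2,6,6-trimethylcyclohex-2-en-1-yl]nona-2,4,6,8-tetraenal | O=C/C=C(C)/C=C/C=C(C)/C=C/[C@H]1C(C)=CCCC1(C)C
F3 | step 15 | methyl 3-{[(2E,4E,6E,8E,10E)-3,7,11,15-tetramethylhexadeca-2,4,6,8,10,14-hexaen-1-yl]sulfonyl}propanoate | COC(=O)CCS(=O)(=O)C/C=C(C)/C=C/C=C(C)/C=C/C=C(C)/CCC=C(C)C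
F4 | step 15 | sodium (2E,4E,6E,8E,10E)-3,7,11,15-tetramethylhexadeca-2,4,6,8,10,14-hexaene-1-sulfinate | [Na+].[O-]S(=O)C/C=C(C)/C=C/C=C(C)/C=C/C=C(C)/CCC=C(C)C
F5 | step 15 | ε-C20 bromide, the C15 bromide corresponding to alcohol 9 | BrC/C=C(C)/C=C/C=C(C)/C=C/[C@H]1C(C)=CCCC1(C)C
F6 | step 13 | methyl (2E,4E,6E,8E,10E)-3,7,11,15-tetramethylhexadeca-2,4,6,8,10,14-hexaen-1-yl carbonate | COC(=O)OC/C=C(C)/C=C/C=C(C)/C=C/C=C(C)/CCC=C(C)C
F7 | step 13 | ε-C20 thiol, (2E,4E,6E,8E)-3,7-dimethyl-9-[(1R)-2,6,6-trimethylcyclohex-2-en-1-yl]nona-2,4,6,8-tetraene-1-thiol | SC/C=C(C)/C=C/C=C(C)/C=C/[C@H]1C(C)=CCCC1(C)C
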